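**Retrosynthetic overview**
1. Cut the depside ester C(=O)–OAr into the ring A acid, 3-formyl-2,4-dimethoxy-6-methylbenzoic acid, and the ring B phenol, allyl 2,4-dihydroxy-3,6-dimethylbenzoate.
2. The CH2OH of ring A is carried as CHO through the coupling, and the CO2H of ring B as its allyl ester.
3. The ring A acid comes from 2,6-dimethoxy-4-methylbenzaldehyde by bromination (positions 3 and 5 are equivalent) and Br→Li→CO2.
4. The ring B ester comes from 2,4-dihydroxy-3,6-dimethylbenzoic acid by carboxylate allylation.
5. No ring is formed; both benzene rings are bought intact. Order: functionalise ring A, protect ring B, join, reduce, deprotect.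

Assumption: the target has no stereocentre and is achiral, so the "single enantiomer" is the compound itself and no stereocontrol is needed; compounds 1 and 7 are taken as catalogue chemicals.

**Route**

Step 1
Reactants: 1 2,6-dimethoxy-4-methylbenzaldehyde
Product: 2 3-bromo-2,6-dimethoxy-4-methylbenzaldehyde
Conditions: NBS (1.0 equiv), MeCN, 0 °C to rt, dark
Reagents that add atoms: N-bromosuccinimide, O=C1CCC(=O)N1Br
Why: Electrophilic aromatic bromination; the only free positions (3 and 5) are equivalent by symmetry and activated by an ortho OMe, a para OMe and an ortho CH3, so one regioisomer forms.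

Step 2
Reactants: 2 3-bromo-2,6-dimethoxy-4-methylbenzaldehyde
Product: 6 3-formyl-2,4-dimethoxy-6-methylbenzoic acid, via lithium morpholino alkoxide 3 (not isolated), via aryllithium 4 (not isolated), via lithium carboxylate 5 (not isolated)
Conditions: morpholine (1.1 equiv), n-BuLi (1.1 equiv), THF, −78 °C; add 2, −78 to −40 °C; n-BuLi (1.05 equiv), −78 °C, 20 min; CO2, −78 °C to rt; 2 M HCl work-up
Reagents that add atoms: carbon dioxide, O=C=O
Why: Lithium morpholide adds to the aldehyde to mask it in situ as an α-amino alkoxide (Comins-type protection), bromine–lithium exchange then gives an aryllithium that is carboxylated by CO2, and acid work-up collapses the hemiaminal back to CHO; its transient carbinol centre is lost again.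

Step 3
Reactants: 7 2,4-dihydroxy-3,6-dimethylbenzoic acid
Product: 8 prop-2-en-1-yl (allyl) 2,4-dihydroxy-3,6-dimethylbenzoate
Conditions: KHCO3 (1.2 equiv), allyl bromide (1.1 equiv), DMF, rt, 16 h
Reagents that add atoms: allyl bromide, C=CCBr
Why: SN2 O-alkylation of the carboxylate; bicarbonate deprotonates the acid but not the phenols, so only the ester forms, and room temperature avoids decarboxylation.

Step 4
Reactants: 6 3-formyl-2,4-dimethoxy-6-methylbenzoic acid; 8 allyl 2,4-dihydroxy-3,6-dimethylbenzoate
Product: 10 allyl 4-[(3-formyl-2,4-dimethoxy-6-methylbenzoyl)oxy]-2-hydroxy-3,6-dimethylbenzoate, via mixed trifluoroacetic anhydride 9 (not isolated)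
Conditions: TFAA (5 equiv), dry toluene, rt, 3 h; aqueous NaHCO3 work-up
Reagents that add atoms: none
Why: Mixed-anhydride (TFAA) depside esterification; the di-ortho-substituted acid gives an acylium-like aroyl trifluoroacetate that acylates the free 4-OH, while the 2-OH is hydrogen-bonded to the ester carbonyl and stays untouched.

Step 5
Reactants: 10 allyl 4-[(3-formyl-2,4-dimethoxy-6-methylbenzoyl)oxy]-2-hydroxy-3,6-dimethylbenzoate
Product: 11 allyl 2-hydroxy-4-{[3-(hydroxymethyl)-2,4-dimethoxy-6-methylbenzoyl]oxy}-3,6-dimethylbenzoate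
Conditions: NaBH4 (0.6 equiv), THF/MeOH 4:1, 0 °C, 20 min; sat. NH4Cl quench
Reagents that add atoms: none
Why: Chemoselective borohydride reduction of the aryl aldehyde; the depside ester is flanked by OMe and CH3 and the allyl ester is hindered and chelated, so neither is attacked at 0 °C.

Step 6
Reactants: 11 allyl 2-hydroxy-4-{[3-(hydroxymethyl)-2,4-dimethoxy-6-methylbenzoyl]oxy}-3,6-dimethylbenzoate
Product: 12 2-hydroxy-4-{[3-(hydroxymethyl)-2,4-dimethoxy-6-methylbenzoyl]oxy}-3,6-dimethylbenzoic acid (CNP0372912.0)
Conditions: Pd(PPh3)4 (5 mol %), morpholine (3 equiv), THF, rt, 1 h; cold 0.5 M citric acid work-up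
Reagents that add atoms: none
Why: Tsuji–Trost deallylation; zerovalent palladium ionises the allyl ester to a π-allyl complex that morpholine traps, under neutral conditions that spare the depside ester and the acid-sensitive electron-rich benzylic alcohol.

**Compound list**
1 | 2,6-dimethoxy-4-methylbenzaldehyde | COc1cc(C)cc(OC)c1C=O | starting material
2 | 3-bromo-2,6-dimethoxy-4-methylbenzaldehyde | COc1cc(C)c(Br)c(OC)c1C=O | intermediate
3 | lithium (3-bromo-2,6-dimethoxy-4-methylphenyl)(morpholin-4-yl)methanolate (racemic, transient) | [Li]OC(N1CCOCC1)c1c(OC)cc(C)c(Br)c1OC | intermediate (not isolated)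
4 | lithium (3-lithio-2,6-dimethoxy-4-methylphenyl)(morpholin-4-yl)methanolate | [Li]OC(N1CCOCC1)c1c(OC)cc(C)c([Li])c1OC | intermediate (not isolated)
5 | lithium 3-[(lithiooxy)(morpholin-4-yl)methyl]-2,4-dimethoxy-6-methylbenzoate | [Li]OC(N1CCOCC1)c1c(OC)cc(C)c(C(=O)O[Li])c1OC | intermediate (not isolated)
6 | 3-formyl-2,4-dimethoxy-6-methylbenzoic acid | COc1cc(C)c(C(=O)O)c(OC)c1C=O | intermediate
7 | 2,4-dihydroxy-3,6-dimethylbenzoic acid | Cc1cc(O)c(C)c(O)c1C(=O)O | starting material
8 | prop-2-en-1-yl 2,4-dihydroxy-3,6-dimethylbenzoate | Cc1cc(O)c(C)c(O)c1C(=O)OCC=C | intermediate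
9 | 3-formyl-2,4-dimethoxy-6-methylbenzoic trifluoroacetic anhydride | COc1cc(C)c(C(=O)OC(=O)C(F)(F)F)c(OC)c1C=O | intermediate (not isolated)
10 | prop-2-en-1-yl 4-[(3-formyl-2,4-dimethoxy-6-methylbenzoyl)oxy]-2-hydroxy-3,6-dimethylbenzoate | COc1cc(C)c(C(=O)Oc2cc(C)c(C(=O)OCC=C)c(O)c2C)c(OC)c1C=O | intermediate
11 | prop-2-en-1-yl 2-hydroxy-4-{[3-(hydroxymethyl)-2,4-dimethoxy-6-methylbenzoyl]oxy}-3,6-dimethylbenzoate | COc1cc(C)c(C(=O)Oc2cc(C)c(C(=O)OCC=C)c(O)c2C)c(OC)c1CO | intermediate
12 | 2-hydroxy-4-{[3-(hydroxymethyl)-2,4-dimethoxy-6-methylbenzoyl]oxy}-3,6-dimethylbenzoic acid | COc1cc(C)c(C(=O)Oc2cc(C)c(C(=O)O)c(O)c2C)c(OC)c1CO | target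

**Count**
Total steps: 6. Longest linear sequence: 5 steps (steps 1, 2, 4, 5, 6); step 3 is the one-step side arm.

**Three steps most likely to fail, and fallbacks**

Step 2. The one-pot masking, exchange and carboxylation can fail if the hindered aldehyde is not fully converted to the amino alkoxide (butyl addition to CHO) or if the aryllithium is butylated by 1-bromobutane. The fallback sets out from 2 and uses an isolated acetal instead of the in situ mask. HC(OMe)3, MeOH and cat. TsOH give 3-bromo-2,6-dimethoxy-4-methylbenzaldehyde dimethyl acetal F1. n-BuLi in THF at −78 °C gives [3-(dimethoxymethyl)-2,4-dimethoxy-6-methylphenyl]lithium F2, and CO2 followed by a mild work-up gives 3-(dimethoxymethyl)-2,4-dimethoxy-6-methylbenzoic acid F3. Stirring F3 in 1 M HCl/THF at rt hydrolyses the acetal, and the route is rejoined at 6.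

Step 4. The strongly acidic TFAA medium could let the aldehyde condense onto the phenol ring or give sluggish acyl transfer because the formyl group disfavours the acylium. The fallback sets out from 6 and moves the acylation to basic conditions through an isolated acyl chloride. Oxalyl chloride and cat. DMF in CH2Cl2 give 3-formyl-2,4-dimethoxy-6-methylbenzoyl chloride F4. F4 is added to 8 in CH2Cl2 containing Et3N and cat. DMAP at 0 °C, where the more acidic, non-chelated 4-OH is acylated, and the route is rejoined at 10.

Step 5. Borohydride in methanol could cleave the phenolic depside ester by methanolysis or hydride attack. The fallback sets out from 10 and reverses the order of the last two operations so that the reduction runs on a carboxylate in water, without alkoxide. Pd(PPh3)4 and morpholine in THF give 4-[(3-formyl-2,4-dimethoxy-6-methylbenzoyl)oxy]-2-hydroxy-3,6-dimethylbenzoic acid F5. F5 is dissolved in aqueous NaHCO3/THF and reduced by NaBH4 at 0 °C, where the ring B carboxylate makes the aryloxide a poorer leaving group; careful acidification gives 12 directly.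

**Further compounds**
F1 | step 2 | 3-bromo-2,6-dimethoxy-4-methylbenzaldehyde dimethyl acetal | COc1cc(C)c(Br)c(OC)c1C(OC)OC
F2 | step 2 | [3-(dimethoxymethyl)-2,4-dimethoxy-6-methylphenyl]lithium | [Li]c1c(C)cc(OC)c(C(OC)OC)c1OC
F3 | step 2 | 3-(dimethoxymethyl)-2,4-dimethoxy-6-methylbenzoic acid | COc1cc(C)c(C(=O)O)c(OC)c1C(OC)OC
F4 | step 4 | 3-formyl-2,4-dimethoxy-6-methylbenzoyl chloride | COc1cc(C)c(C(Cl)=O)c(OC)c1C=O
F5 | step 5 | 4-[(3-formyl-2,4-dimethoxy-6-methylbenzoyl)oxy]-2-hydroxy-3,6-dimethylbenzoic acid | COc1cc(C)c(C(=O)Oc2cc(C)c(C(=O)O)c(O)c2C)c(OC)c1C=O
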